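## Analysis of the target

The target is a (2S)-flavanone. Ring A is a phloroglucinol-type benzene (C5-OH, C7-OH, O1 on C8a) with a prenyl group at C6. Ring C is the dihydropyranone (O1, C2, C3, C4=O), and ring B is a catechol (C3'-OH, C4'-OH) with an (E)-geranyl chain at C5'. C2 is the only stereocentre. It is benzylic, β to the ketone and bound to a phenolic oxygen, so base can erase it by reversible E1cB opening to the 2'-hydroxychalcone. The prenyl group sits between two phenols and the geranyl group next to one, so acids invite chroman formation and cation–olefin cyclisation, and three trisubstituted alkenes rule out hydrogenolysis. The hidden difficulty is regiochemical: C6 and C8 differ only in their relation to ring C, so closing ring C onto a prenylated phloroglucinol means telling two nearly identical phenols apart. The feature used here is that C4a and C8a are neighbouring ring A carbons carrying both ring C bonds (C4a–C4 acyl, C8a–O1), with the C5 oxygen ortho to C4a. Without those two bonds, the rest of ring A (O5, C6-prenyl, O7, C8-H) is mirror-symmetric about the C6···C8a axis.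

## Retrosynthetic reasoning

26 is traced back to its tetrakis-MOM ether 25. MOM ethers direct the lithiations used earlier, survive fluoride and organolithium reagents, and come off without hydrogen or strong base.

In 25 the bonds O1–C8a and C4–C4a are cut together. Both end on adjacent ring A carbons, so ring A becomes aryne 24 and the rest becomes the β-hydroxy ester 23, which supplies O1, C2, C3, C4 and ring B. The cut is placed here for three reasons. First, the alkoxy group beside the triple bond of 24 dictates that oxygen goes to C8a and the acyl carbon to C4a. Second, the ring A unit is symmetric before the aryne is made, so the prenyl group can only end at C6. Third, C2 is not touched, so its configuration can be set earlier by a reliable catalytic reduction. The forward reaction has to join the fragments, close ring C and keep C2 intact.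

Aryne 24 comes from the 2-silylaryl triflate 13 by fluoride-induced elimination. 13 is traced back through carbamate 11 (ortho-silylation directed by the carbamate) and carbamate 7 to the symmetric phenol 6. Both ortho positions of 6 are equivalent, so no regiochemical question arises. Phenol 6 comes from aryl chloride 5 by hydroxylation. The prenyl group of 5 is placed by lithiation of 2 at the one position flanked by two MOM ethers, followed by allylation with 3. 2 is the bis-MOM ether of 1.

Hydroxy ester 23 comes from β-keto ester 22 by asymmetric transfer hydrogenation, which sets C2. 22 comes from aldehyde 20 and diazo ester 21 (C3 and C4 added in one step). The geranyl chain of 20 is installed on acetal 16 by bromine–lithium exchange and SN2 allylation with 17, so the (E)-alkene is bought, not made. 16 derives from 14 through 15.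

## Alternatives that were turned down

Alternative 1: the textbook route cuts O1–C2 and C3(α)–C(β). Claisen–Schmidt condensation of acetophenone A1 with aldehyde 20 would give 2'-hydroxychalcone A2, and a catalytic asymmetric oxa-Michael cyclisation would give 25. It was turned down for three reasons. A1 already contains the regiochemical problem, because only the phenol remote from the prenyl group may be free. Non-activated 2'-hydroxychalcones cyclise reversibly, so the catalyst must also outrun racemisation of its own product; the known remedy, an activating ester at C3, ends in an acidic decarboxylation that the isoprenoid chains would not survive. The key step forms one C–O bond and gives nothing else.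

Alternative 2: cut C2–C1'. Enantioselective 1,4-addition of arylboronic acid A4 to chromone A3 with a chiral rhodium or palladium catalyst would give 25. This is the soundest alternative for the stereocentre. It was turned down on step economy and on what the key step builds: A3 still needs a regiocontrolled ring A plus an extra carbon for C2, and A4 needs a boron at C1' in addition to the geranyl group. The 5-OMOM group peri to the carbonyl, buttressed by the C6 prenyl group, should slow the addition while the electron-rich A4 protodeboronates. The step forms a single C–C bond and closes no ring.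

Alternative 3: cut C6–prenyl and C5'–geranyl last. (S)-Eriodictyol A5 would be converted into the bis-tertiary ether A6 (5-O-(1,1-dimethylallyl), 4'-O-linalyl, 7- and 3'-O-MOM). A double aromatic Claisen rearrangement would then deliver both chains regiospecifically, since each ether has only one free ortho position, and 26 would follow after removal of the two MOM groups. It was turned down because making A6 means telling four phenols apart and forcing a tertiary ether onto the hydrogen-bonded, peri-hindered 5-OH. The linalyl ether would rearrange through chair and boat transition states to a geranyl/neryl mixture. The heat needed would also erode C2 by ring opening.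

Key step: step 12

Assumption: the SMILES is read as the (2S)-flavanone with an (E)-geranyl group at C5'; compounds 1, 3, 14, 17 and 21 are taken as commercial.

## Route

Step 1
Reactants: 1 5-chlorobenzene-1,3-diol
Product: 2 1-chloro-3,5-bis(methoxymethoxy)benzene
Conditions: MOMCl (2.5 equiv), NaH (2.5 equiv), DMF, 0 °C to rt
Reagents that add atoms: chloromethyl methyl ether, COCCl
Why: Williamson O-alkylation of both phenoxides; the MOM ethers serve later as ortho-directing groups and are stable to organolithiums and fluoride.

Step 2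
Reactants: 2 1-chloro-3,5-bis(methoxymethoxy)benzene; 3 1-bromo-3-methylbut-2-ene (prenyl bromide)
Product: 5 5-chloro-1,3-bis(methoxymethoxy)-2-(3-methylbut-2-en-1-yl)benzene, via aryllithium 4 (not isolated)
Conditions: n-BuLi (1.1 equiv), THF, 0 °C; CuBr·SMe2 (1.0 equiv), −78 °C; 3 (1.2 equiv), −78 °C to rt
Reagents that add atoms: none
Why: Directed ortho-metalation should occur at the only position flanked by two OMOM groups (the chloride is not exchanged by n-BuLi and lies para to the lithium, so no aryne can form). Transmetalation to copper and SN2 attack at the primary carbon of 3 should give the normal prenyl group.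

Step 3
Reactants: 5 5-chloro-1,3-bis(methoxymethoxy)-2-(3-methylbut-2-en-1-yl)benzene
Product: 6 3,5-bis(methoxymethoxy)-4-(3-methylbut-2-en-1-yl)phenol
Conditions: Pd2(dba)3 (2 mol %), t-BuXPhos (8 mol %), KOH (3 equiv), 1,4-dioxane/H2O (1:1), 100 °C; then aq. NH4Cl
Reagents that add atoms: potassium hydroxide, [K+].[OH-]
Why: Palladium-catalysed C–O cross-coupling of an aryl chloride with hydroxide, made possible by the bulky biaryl phosphine; MOM ethers and the alkene are inert to hot aqueous base, and the product is a mirror-symmetric phenol.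

Step 4
Reactants: 6 3,5-bis(methoxymethoxy)-4-(3-methylbut-2-en-1-yl)phenol
Product: 7 3,5-bis(methoxymethoxy)-4-(3-methylbut-2-en-1-yl)phenyl N-(propan-2-yl)carbamate
Conditions: i-PrNCO (1.5 equiv), Et3N (20 mol %), CH2Cl2, rt
Reagents that add atoms: isopropyl isocyanate, CC(C)N=C=O
Why: Addition of the phenol to the isocyanate; the N-isopropyl carbamate is a strong ortho-director that can later be cleaved under mild, non-hydrolytic conditions.

Step 5
Reactants: 7 3,5-bis(methoxymethoxy)-4-(3-methylbut-2-en-1-yl)phenyl N-(propan-2-yl)carbamate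
Product: 11 3,5-bis(methoxymethoxy)-4-(3-methylbut-2-en-1-yl)-2-(trimethylsilyl)phenyl N-(propan-2-yl)carbamate, via N-silyl carbamate 8 (not isolated), via aryllithium 9 (not isolated), via N-silyl C-silyl carbamate 10 (not isolated)
Conditions: TBSOTf (1.1 equiv), TMEDA (1.1 equiv), Et2O, 0 °C to rt; then TMEDA (2 equiv), n-BuLi (2.2 equiv), −78 °C; TMSCl (3 equiv), −78 °C to rt; cold aq. NaHSO4 work-up
Reagents that add atoms: chlorotrimethylsilane, C[Si](C)(C)Cl
Why: In situ N-silylation masks the N–H; carbamate-directed ortho-lithiation then occurs at one of the two equivalent positions between the carbamate and an OMOM group and is trapped by TMSCl. The labile N–Si bond is hydrolysed on work-up.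

Step 6
Reactants: 11 3,5-bis(methoxymethoxy)-4-(3-methylbut-2-en-1-yl)-2-(trimethylsilyl)phenyl N-(propan-2-yl)carbamate
Product: 13 3,5-bis(methoxymethoxy)-4-(3-methylbut-2-en-1-yl)-2-(trimethylsilyl)phenyl trifluoromethanesulfonate, via silylphenol 12 (not isolated)
Conditions: DBU (1.5 equiv), Et2NH (1.2 equiv), MeCN, 40 °C; then PhNTf2 (1.5 equiv), rt
Reagents that add atoms: N-phenylbis(trifluoromethanesulfonimide), O=S(=O)(N(c1ccccc1)S(=O)(=O)C(F)(F)F)C(F)(F)F
Why: E1cB cleavage of the N-monoalkyl carbamate releases the phenoxide (the isocyanate is trapped by Et2NH as a urea), and the phenoxide is triflated in the same flask. This gives the standard 2-silylaryl triflate aryne precursor without acid.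

Step 7
Reactants: 14 3-bromo-4,5-dihydroxybenzaldehyde
Product: 15 3-bromo-4,5-bis(methoxymethoxy)benzaldehyde
Conditions: MOMCl (2.5 equiv), NaH (2.5 equiv), DMF, 0 °C to rt
Reagents that add atoms: chloromethyl methyl ether, COCCl
Why: Williamson O-alkylation of the catechol; the aldehyde has no α-hydrogen and is untouched.

Step 8
Reactants: 15 3-bromo-4,5-bis(methoxymethoxy)benzaldehyde
Product: 16 1-bromo-5-(dimethoxymethyl)-2,3-bis(methoxymethoxy)benzene
Conditions: HC(OMe)3 (3 equiv), PPTS (5 mol %), MeOH, rt; Et3N quench
Reagents that add atoms: trimethyl orthoformate, COC(OC)OC; methanol, CO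
Why: Acid-catalysed acetalisation masks the aldehyde for the organolithium step; PPTS at room temperature is too weak to cleave aryl MOM ethers.

Step 9
Reactants: 16 1-bromo-5-(dimethoxymethyl)-2,3-bis(methoxymethoxy)benzene; 17 (2E)-1-bromo-3,7-dimethylocta-2,6-diene (geranyl bromide)
Product: 20 3-[(2E)-3,7-dimethylocta-2,6-dien-1-yl]-4,5-bis(methoxymethoxy)benzaldehyde, via aryllithium 18 (not isolated), via geranylated acetal 19 (not isolated)
Conditions: n-BuLi (1.05 equiv), THF, −78 °C; CuBr·SMe2 (1.0 equiv); 17 (1.1 equiv), −78 to 0 °C; then 1 M aq. oxalic acid/THF, rt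
Reagents that add atoms: water, O
Why: Bromine–lithium exchange (assisted by the ortho OMOM group), transmetalation to copper and SN2 attack at the primary carbon of 17 should keep the (E)-alkene, which is never part of a metal allyl. The dimethyl acetal hydrolyses under mild acid that leaves the MOM ethers intact.

Step 10
Reactants: 20 3-[(2E)-3,7-dimethylocta-2,6-dien-1-yl]-4,5-bis(methoxymethoxy)benzaldehyde; 21 ethyl diazoacetate
Product: 22 ethyl 3-{3-[(2E)-3,7-dimethylocta-2,6-dien-1-yl]-4,5-bis(methoxymethoxy)phenyl}-3-oxopropanoate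
Conditions: 21 (1.3 equiv), SnCl2 (10 mol %), CH2Cl2, rt
Reagents that add atoms: none
Why: Roskamp reaction: Lewis-acid-promoted addition of the diazo ester to the aldehyde, then 1,2-hydride shift with loss of N2, gives the β-keto ester in one step; no metal carbene is formed, so the alkenes are not cyclopropanated.

Step 11
Reactants: 22 ethyl 3-{3-[(2E)-3,7-dimethylocta-2,6-dien-1-yl]-4,5-bis(methoxymethoxy)phenyl}-3-oxopropanoate
Product: 23 ethyl (3S)-3-{3-[(2E)-3,7-dimethylocta-2,6-dien-1-yl]-4,5-bis(methoxymethoxy)phenyl}-3-hydroxypropanoate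
Conditions: RuCl(p-cymene)[(S,S)-TsDPEN] (1 mol %), HCO2H/Et3N (5:2), DMF, 40 °C
Reagents that add atoms: none
Why: Noyori asymmetric transfer hydrogenation of an aryl ketone; the (S,S)-catalyst should deliver hydride to the same face as in acetophenone-type substrates, giving the (S)-carbinol that becomes C2. The outer-sphere mechanism without H2 leaves the three alkenes untouched.

Step 12
Reactants: 13 3,5-bis(methoxymethoxy)-4-(3-methylbut-2-en-1-yl)-2-(trimethylsilyl)phenyl trifluoromethanesulfonate; 23 ethyl (3S)-3-{3-[(2E)-3,7-dimethylocta-2,6-dien-1-yl]-4,5-bis(methoxymethoxy)phenyl}-3-hydroxypropanoate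
Product: 25 (2S)-2-{3-[(2E)-3,7-dimethylocta-2,6-dien-1-yl]-4,5-bis(methoxymethoxy)phenyl}-5,7-bis(methoxymethoxy)-6-(3-methylbut-2-en-1-yl)-2,3-dihydro-4H-chromen-4-one, via aryne 24 (not isolated)
Conditions: 13 (1.5 equiv, slow addition), 23 (1.0 equiv), CsF (4 equiv), THF, 50 °C
Reagents that add atoms: none
Why: Proposed new method: fluoride attack on silicon in 13 expels triflate and gives aryne 24, whose triple bond lies between the future C8a and C4a; the hydroxyl oxygen of 23 (hydrogen-bonded to fluoride or as its caesium alkoxide) adds to C8a, and the aryl anion left at C4a attacks the ethyl ester three atoms away and expels ethoxide, so that O1–C8a and C4–C4a form in one operation and ring C closes by 6-exo-trig acyl substitution. The closest known reaction types are the aryne–salicylate annulation to xanthones, which follows the same O-arylation/intramolecular acyl substitution sequence, and the acyl C–O insertion of carboxylic acids into arynes; new here is the aliphatic β-hydroxy ester as partner. Regiochemistry is set by the OMOM group beside the triple bond: as in 3-alkoxyarynes generally, it makes the remote aryne carbon the more linear and more electrophilic one and stabilises the anion that develops next to it, so oxygen goes to C8a and the acyl carbon to C4a. Because the ring A unit was mirror-symmetric before the aryne was made, the prenyl group can only end at C6, and no 8-prenyl isomer is possible. No bond to C2 is formed or broken, so the configuration of 23 is carried over and the descriptor stays (S). The step needs cyclisation to outrun protonation of the aryl anion and needs the product not to racemise by E1cB ring opening; the nearby ester (six-membered transition state), THF in which CsF and its HF adducts barely dissolve, slow addition of 13 and a moderate temperature are meant to secure both.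

Step 13
Reactants: 25 (2S)-2-{3-[(2E)-3,7-dimethylocta-2,6-dien-1-yl]-4,5-bis(methoxymethoxy)phenyl}-5,7-bis(methoxymethoxy)-6-(3-methylbut-2-en-1-yl)-2,3-dihydro-4H-chromen-4-one
Product: 26 (2S)-2-{3-[(2E)-3,7-dimethylocta-2,6-dien-1-yl]-4,5-dihydroxyphenyl}-5,7-dihydroxy-6-(3-methylbut-2-en-1-yl)-2,3-dihydro-4H-chromen-4-one
Conditions: 3 M aq. HCl/MeOH (1:5), 40 °C, argon
Reagents that add atoms: none
Why: Acid-catalysed transacetalisation of the four aryl MOM ethers to dimethoxymethane; dilute methanolic acid at mild temperature should be fast enough for aryl MOM ethers while protonation of the trisubstituted alkenes remains slow. C2 is configurationally stable under acid.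

## Compound list

1 | 5-chlorobenzene-1,3-diol | Oc1cc(O)cc(Cl)c1 | starting material
2 | 1-chloro-3,5-bis(methoxymethoxy)benzene | COCOc1cc(Cl)cc(OCOC)c1 | intermediate
3 | 1-bromo-3-methylbut-2-ene (prenyl bromide) | CC(C)=CCBr | starting material
4 | [4-chloro-2,6-bis(methoxymethoxy)phenyl]lithium | COCOc1cc(Cl)cc(OCOC)c1[Li] | intermediate
5 | 5-chloro-1,3-bis(methoxymethoxy)-2-(3-methylbut-2-en-1-yl)benzene | COCOc1cc(Cl)cc(OCOC)c1CC=C(C)C | intermediate
6 | 3,5-bis(methoxymethoxy)-4-(3-methylbut-2-en-1-yl)phenol | COCOc1cc(O)cc(OCOC)c1CC=C(C)C | intermediate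
7 | 3,5-bis(methoxymethoxy)-4-(3-methylbut-2-en-1-yl)phenyl N-(propan-2-yl)carbamate | CC(C)NC(=O)Oc1cc(OCOC)c(CC=C(C)C)c(OCOC)c1 | intermediate
8 | 3,5-bis(methoxymethoxy)-4-(3-methylbut-2-en-1-yl)phenyl N-(tert-butyldimethylsilyl)-N-(propan-2-yl)carbamate | CC(C)N(C(=O)Oc1cc(OCOC)c(CC=C(C)C)c(OCOC)c1)[Si](C)(C)C(C)(C)C | intermediate
9 | ortho-lithiated derivative of 8 (lithium at C2 of the aryl ring) | CC(C)N(C(=O)Oc1cc(OCOC)c(CC=C(C)C)c(OCOC)c1[Li])[Si](C)(C)C(C)(C)C | intermediate
10 | 3,5-bis(methoxymethoxy)-4-(3-methylbut-2-en-1-yl)-2-(trimethylsilyl)phenyl N-(tert-butyldimethylsilyl)-N-(propan-2-yl)carbamate | CC(C)N(C(=O)Oc1cc(OCOC)c(CC=C(C)C)c(OCOC)c1[Si](C)(C)C)[Si](C)(C)C(C)(C)C | intermediate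
11 | 3,5-bis(methoxymethoxy)-4-(3-methylbut-2-en-1-yl)-2-(trimethylsilyl)phenyl N-(propan-2-yl)carbamate | CC(C)NC(=O)Oc1cc(OCOC)c(CC=C(C)C)c(OCOC)c1[Si](C)(C)C | intermediate
12 | 3,5-bis(methoxymethoxy)-4-(3-methylbut-2-en-1-yl)-2-(trimethylsilyl)phenol | Oc1cc(OCOC)c(CC=C(C)C)c(OCOC)c1[Si](C)(C)C | intermediate
13 | 3,5-bis(methoxymethoxy)-4-(3-methylbut-2-en-1-yl)-2-(trimethylsilyl)phenyl trifluoromethanesulfonate | O=S(=O)(Oc1cc(OCOC)c(CC=C(C)C)c(OCOC)c1[Si](C)(C)C)C(F)(F)F | intermediate
14 | 3-bromo-4,5-dihydroxybenzaldehyde | O=Cc1cc(O)c(O)c(Br)c1 | starting material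
15 | 3-bromo-4,5-bis(methoxymethoxy)benzaldehyde | O=Cc1cc(OCOC)c(OCOC)c(Br)c1 | intermediate
16 | 1-bromo-5-(dimethoxymethyl)-2,3-bis(methoxymethoxy)benzene | COC(OC)c1cc(OCOC)c(OCOC)c(Br)c1 | intermediate
17 | (2E)-1-bromo-3,7-dimethylocta-2,6-diene (geranyl bromide) | CC(C)=CCC/C(C)=C/CBr | starting material
18 | [5-(dimethoxymethyl)-2,3-bis(methoxymethoxy)phenyl]lithium | COC(OC)c1cc(OCOC)c(OCOC)c([Li])c1 | intermediate
19 | 5-(dimethoxymethyl)-1-[(2E)-3,7-dimethylocta-2,6-dien-1-yl]-2,3-bis(methoxymethoxy)benzene | COC(OC)c1cc(OCOC)c(OCOC)c(C/C=C(\C)CCC=C(C)C)c1 | intermediate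
20 | 3-[(2E)-3,7-dimethylocta-2,6-dien-1-yl]-4,5-bis(methoxymethoxy)benzaldehyde | O=Cc1cc(OCOC)c(OCOC)c(C/C=C(\C)CCC=C(C)C)c1 | intermediate
21 | ethyl diazoacetate | CCOC(=O)C=[N+]=[N-] | starting material
22 | ethyl 3-{3-[(2E)-3,7-dimethylocta-2,6-dien-1-yl]-4,5-bis(methoxymethoxy)phenyl}-3-oxopropanoate | CCOC(=O)CC(=O)c1cc(OCOC)c(OCOC)c(C/C=C(\C)CCC=C(C)C)c1 | intermediate
23 | ethyl (3S)-3-{3-[(2E)-3,7-dimethylocta-2,6-dien-1-yl]-4,5-bis(methoxymethoxy)phenyl}-3-hydroxypropanoate | CCOC(=O)C[C@H](O)c1cc(OCOC)c(OCOC)c(C/C=C(\C)CCC=C(C)C)c1 | intermediate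
24 | 3,5-bis(methoxymethoxy)-4-(3-methylbut-2-en-1-yl)benzyne (1,2-didehydrobenzene) | COCOC1=CC#CC(OCOC)=C1CC=C(C)C | intermediate
25 | (2S)-2-{3-[(2E)-3,7-dimethylocta-2,6-dien-1-yl]-4,5-bis(methoxymethoxy)phenyl}-5,7-bis(methoxymethoxy)-6-(3-methylbut-2-en-1-yl)-2,3-dihydro-4H-chromen-4-one | CC(C)=CCC/C(C)=C/Cc1cc([C@@H]2CC(=O)c3c(cc(OCOC)c(CC=C(C)C)c3OCOC)O2)cc(OCOC)c1OCOC | intermediate
26 | (2S)-2-{3-[(2E)-3,7-dimethylocta-2,6-dien-1-yl]-4,5-dihydroxyphenyl}-5,7-dihydroxy-6-(3-methylbut-2-en-1-yl)-2,3-dihydro-4H-chromen-4-one | CC(C)=CCC/C(C)=C/Cc1cc([C@@H]2CC(=O)c3c(cc(O)c(CC=C(C)C)c3O)O2)cc(O)c1O | target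

## Step count and least certain steps

Total: 13 steps. Longest linear sequence: 8 steps (steps 1 to 6, then 12 and 13); the ring B branch (steps 7 to 11) joins at step 12.

Step 12 (key step, proposed new method). The most likely failure is protonation of the aryl anion, by the hydroxyl proton or by bifluoride, before it reaches the ester. That would end in a plain aryl ether that cannot be closed under conditions the isoprenoid chains tolerate. A second risk is erosion of enantiomeric purity, by retro-aldol equilibration of 23 or by E1cB ring opening and reclosure of 25 in the basic fluoride medium. The fallback uses known chemistry, Mitsunobu etherification followed by Parham cyclisation, and sets out from carbamate 7 and keto ester 22. Lithio species 9, made as in step 5, is quenched with iodine and gives after the same work-up 2-iodo-3,5-bis(methoxymethoxy)-4-(3-methylbut-2-en-1-yl)phenyl N-(propan-2-yl)carbamate F1. Cleavage with DBU/Et2NH gives 2-iodo-3,5-bis(methoxymethoxy)-4-(3-methylbut-2-en-1-yl)phenol F2. Keto ester 22 is reduced with the (R,R)-configured catalyst to ethyl (3R)-3-{3-[(2E)-3,7-dimethylocta-2,6-dien-1-yl]-4,5-bis(methoxymethoxy)phenyl}-3-hydroxypropanoate F3. Mitsunobu coupling of F2 with F3 (PPh3, DIAD) inverts the carbinol centre and gives ethyl (3S)-3-{3-[(2E)-3,7-dimethylocta-2,6-dien-1-yl]-4,5-bis(methoxymethoxy)phenyl}-3-[2-iodo-3,5-bis(methoxymethoxy)-4-(3-methylbut-2-en-1-yl)phenoxy]propanoate F4. Iodine–magnesium exchange with i-PrMgCl·LiCl at −40 °C then lets the aryl Grignard attack the ester intramolecularly, and the route is rejoined at 25. The same aryl anion equivalent is thus generated in an aprotic medium with the C–O bond already in place.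

Step 5. Deprotonation at the benzylic and allylic CH2 of the prenyl group, which is flanked by two OMOM groups, could compete with ring lithiation. The silyl triflate could also attack a MOM ether, or a second silylation could follow at the other ortho position. The fallback sets out from phenol 6 and swaps deprotonation for halogen–lithium exchange. Bromination with NBS in CH2Cl2 at −78 °C, where the phloroglucinol-type ring should react much faster than the alkene and both ortho positions are equivalent, gives 2-bromo-3,5-bis(methoxymethoxy)-4-(3-methylbut-2-en-1-yl)phenol F5. HMDS gives [2-bromo-3,5-bis(methoxymethoxy)-4-(3-methylbut-2-en-1-yl)phenoxy]trimethylsilane F6. n-BuLi at −78 °C triggers bromine–lithium exchange and a retro-Brook 1,3-silyl shift to the lithium salt of 12, which is triflated with Tf2O to rejoin the route at 13.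

Step 9. The aryl copper species may attack geranyl bromide at the tertiary terminus (SN2' pathway, branched linalyl-type isomer), or the aryllithium may be butylated by the 1-bromobutane formed in the exchange. The fallback sets out from bromide 15 and is a palladium-catalysed Suzuki–Miyaura coupling with commercial (E)-geranylboronic acid pinacol ester, using a bulky biaryl phosphine chosen for the linear product. It leads directly to 20, makes no new compound and skips the acetal.

Step 10. The electron-rich aldehyde may react sluggishly, and prolonged contact with the Lewis acid may start ionisation of a MOM ether or cyclisation of the geranyl chain. The fallback sets out from 20. Aldol addition of the lithium enolate of ethyl acetate (LDA, THF, −78 °C) gives racemic ethyl 3-{3-[(2E)-3,7-dimethylocta-2,6-dien-1-yl]-4,5-bis(methoxymethoxy)phenyl}-3-hydroxypropanoate F7, and oxidation with Dess–Martin periodinane returns to 22.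

Step 13. Acid-promoted cyclisation of the prenyl or geranyl group onto the freed phenols (chroman formation) may compete with acetal cleavage. The fallback sets out from 25 and avoids free Brønsted acid. TMSOTf with 2,2'-bipyridyl in CH2Cl2 at 0 °C converts the four aryl MOM ethers into aryl silyl ethers, giving the tetrakis(trimethylsilyl) ether F8 of the target, and addition of water at near-neutral pH hydrolyses these to 26.

## Further compounds

F1 | step 12 | 2-iodo-3,5-bis(methoxymethoxy)-4-(3-methylbut-2-en-1-yl)phenyl N-(propan-2-yl)carbamate | CC(C)NC(=O)Oc1cc(OCOC)c(CC=C(C)C)c(OCOC)c1I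
F2 | step 12 | 2-iodo-3,5-bis(methoxymethoxy)-4-(3-methylbut-2-en-1-yl)phenol | Oc1cc(OCOC)c(CC=C(C)C)c(OCOC)c1I
F3 | step 12 | ethyl (3R)-3-{3-[(2E)-3,7-dimethylocta-2,6-dien-1-yl]-4,5-bis(methoxymethoxy)phenyl}-3-hydroxypropanoate | CCOC(=O)C[C@@H](O)c1cc(OCOC)c(OCOC)c(C/C=C(\C)CCC=C(C)C)c1
F4 | step 12 | ethyl (3S)-3-{3-[(2E)-3,7-dimethylocta-2,6-dien-1-yl]-4,5-bis(methoxymethoxy)phenyl}-3-[2-iodo-3,5-bis(methoxymethoxy)-4-(3-methylbut-2-en-1-yl)phenoxy]propanoate | CCOC(=O)C[C@H](Oc1cc(OCOC)c(CC=C(C)C)c(OCOC)c1I)c1cc(OCOC)c(OCOC)c(C/C=C(\C)CCC=C(C)C)c1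
F5 | step 5 | 2-bromo-3,5-bis(methoxymethoxy)-4-(3-methylbut-2-en-1-yl)phenol | Oc1cc(OCOC)c(CC=C(C)C)c(OCOC)c1Br
F6 | step 5 | [2-bromo-3,5-bis(methoxymethoxy)-4-(3-methylbut-2-en-1-yl)phenoxy]trimethylsilane | C[Si](C)(C)Oc1cc(OCOC)c(CC=C(C)C)c(OCOC)c1Br
F0 | step 9 | none | none
F7 | step 10 | ethyl 3-{3-[(2E)-3,7-dimethylocta-2,6-dien-1-yl]-4,5-bis(methoxymethoxy)phenyl}-3-hydroxypropanoate (racemic) | CCOC(=O)CC(O)c1cc(OCOC)c(OCOC)c(C/C=C(\C)CCC=C(C)C)c1
F8 | step 13 | (2S)-2-{3-[(2E)-3,7-dimethylocta-2,6-dien-1-yl]-4,5-bis(trimethylsilyloxy)phenyl}-6-(3-methylbut-2-en-1-yl)-5,7-bis(trimethylsilyloxy)-2,3-dihydro-4H-chromen-4-one | CC(C)=CCC/C(C)=C/Cc1cc([C@@H]2CC(=O)c3c(cc(O[Si](C)(C)C)c(CC=C(C)C)c3O[Si](C)(C)C)O2)cc(O[Si](C)(C)C)c1O[Si](C)(C)C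
A1 | alternative 1 | 1-[6-hydroxy-2,4-bis(methoxymethoxy)-3-(3-methylbut-2-en-1-yl)phenyl]ethan-1-one | CC(=O)c1c(O)cc(OCOC)c(CC=C(C)C)c1OCOC
A2 | alternative 1 | (2E)-3-{3-[(2E)-3,7-dimethylocta-2,6-dien-1-yl]-4,5-bis(methoxymethoxy)phenyl}-1-[6-hydroxy-2,4-bis(methoxymethoxy)-3-(3-methylbut-2-en-1-yl)phenyl]prop-2-en-1-one | O=C(/C=C/c1cc(OCOC)c(OCOC)c(C/C=C(\C)CCC=C(C)C)c1)c1c(O)cc(OCOC)c(CC=C(C)C)c1OCOC
A3 | alternative 2 | 5,7-bis(methoxymethoxy)-6-(3-methylbut-2-en-1-yl)-4H-chromen-4-one | O=c1ccoc2cc(OCOC)c(CC=C(C)C)c(OCOC)c12
A4 | alternative 2 | {3-[(2E)-3,7-dimethylocta-2,6-dien-1-yl]-4,5-bis(methoxymethoxy)phenyl}boronic acid | OB(O)c1cc(OCOC)c(OCOC)c(C/C=C(\C)CCC=C(C)C)c1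
A5 | alternative 3 | (2S)-2-(3,4-dihydroxyphenyl)-5,7-dihydroxy-2,3-dihydro-4H-chromen-4-one ((S)-eriodictyol) | c1cc([C@@H]2CC(=O)c3c(cc(O)cc3O)O2)cc(O)c1O
A6 | alternative 3 | (2S)-2-{4-[(3,7-dimethylocta-1,6-dien-3-yl)oxy]-3-(methoxymethoxy)phenyl}-7-(methoxymethoxy)-5-[(2-methylbut-3-en-2-yl)oxy]-2,3-dihydro-4H-chromen-4-one | c1cc([C@@H]2CC(=O)c3c(cc(OCOC)cc3OC(C)(C)C=C)O2)cc(OCOC)c1OC(C)(C=C)CCC=C(C)C
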